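**Plan**

1. Numbering: ring A = C1–C9–C5–C6–C7–C8 (C9 ketone, C5 geranyl, C8 gem-dimethyl, C1 benzoyl); ring B = C1–C2–C3–C4–C5–C9; C10 joins C7 to C11; cyclopentanone = C3–C11–C12–C13–C14.
2. Retrosynthesis: after removal of the C1 benzoyl group and masking of C13, the cage is cut at C4–C5 and C1–C2. This works because the quaternary C3, shared by the cyclopentanone and ring B, carries both ring-B carbonyls (C2, C4), whose partners C1 and C5 are the two α-carbons of the C9 ketone of ring A, while C3 stays tied to ring A through C11–C10–C7.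
3. Further cuts: C5–geranyl, C8–CH3, C3–C14 and C11–C12 (cyclopentanone), C11=C3 (Knoevenagel), C7–C10 (allylation of 3-ethoxycyclohexenone).
4. Forward order: ring-A enone with the C7 acetaldehyde arm → alkylidene malonate → cyclopentanone → C13 ketal, geranyl at C5, second methyl at C8 → diacid, enol silane, bis(acyl chloride) → one step closes the seven-membered ring and ring B → bridgehead benzoylation, ketal removal.
5. Stereochemistry: C7 from a palladium-catalysed asymmetric allylic alkylation; C11 from a copper bis(oxazoline)-catalysed Mukaiyama–Michael addition (catalyst control, C7 being too remote); C3, C5 and C1 from the tether and the cage in the key step and the benzoylation; the E-alkene comes with geranyl bromide.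

Key step: step 15

Assumption: the ligand enantiomers in steps 2 and 8 are defined as those that give (S)-4 and the C11 configuration of 14; one calibration run settles each choice.

**Route**

Step 1
Reactants: 1 3-ethoxycyclohex-2-en-1-one
Product: 3 allyl 5-ethoxycyclohexa-1,5-dien-1-yl carbonate, via lithium dienolate 2 (not isolated)
Conditions: LiN(SiMe3)2, TMEDA, THF, −78 °C; then allyl chloroformate, −78 → 0 °C
Reagents that add atoms: allyl chloroformate, C=CCOC(=O)Cl
Why: Kinetic deprotonation of the vinylogous ester at C6 gives the cross-conjugated dienolate, which in the presence of TMEDA is acylated on oxygen by the chloroformate (enol carbonate formation), and no stereocentre is created.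

Step 2
Reactants: 3 allyl 5-ethoxycyclohexa-1,5-dien-1-yl carbonate
Product: 4 (S)-6-allyl-3-ethoxycyclohex-2-en-1-one
Conditions: Pd2(dba)3·CHCl3 (2.5 mol %), N,N′-(trans-cyclohexane-1,2-diyl)bis[2-(diphenylphosphanyl)benzamide] (6 mol %, one enantiomer, chosen to give (S)-4), 1,4-dioxane, 23 °C
Reagents that add atoms: none
Why: In this decarboxylative asymmetric allylic alkylation (Tsuji–Trost type) zerovalent palladium ionises the allyl carbonate, CO2 is lost and the dienolate recombines with the π-allyl unit at C6 inside the chiral pocket of the diphosphine, which should set the future C7 as S under neutral conditions that do not epimerise the new α-stereocentre.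

Step 3
Reactants: 4 (S)-6-allyl-3-ethoxycyclohex-2-en-1-one
Product: 6 (S)-4-allyl-3-methylcyclohex-2-en-1-one, via tertiary allylic alcohol 5 (not isolated)
Conditions: MeLi, CeCl3, THF, −78 °C; then 1 M HCl, THF, 23 °C
Reagents that add atoms: methyllithium, [Li]C; water, O
Why: Stork–Danheiser enone transposition, in which the weakly basic organocerium reagent adds 1,2 to the vinylogous ester carbonyl without enolising the adjacent stereocentre and acid hydrolysis of the enol ether with loss of water and ethanol gives the 3-methyl enone, the stereocentre (C7 of the target) not being involved.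

Step 4
Reactants: 6 (S)-4-allyl-3-methylcyclohex-2-en-1-one
Product: 7 2-[(1S)-2-methyl-4-oxocyclohex-2-en-1-yl]acetaldehyde
Conditions: O3, CH2Cl2/MeOH, −78 °C (Sudan Red 7B end point); then PPh3, −78 → 23 °C
Reagents that add atoms: ozone, [O-][O+]=O
Why: Ozonolysis with reductive work-up cleaves the electron-rich terminal alkene far faster than the electron-poor enone C=C, so the C10–C11 aldehyde arm is unveiled while ring A is untouched.

Step 5
Reactants: 7 2-[(1S)-2-methyl-4-oxocyclohex-2-en-1-yl]acetaldehyde; 8 dimethyl malonate
Product: 9 dimethyl 2-{2-[(1S)-2-methyl-4-oxocyclohex-2-en-1-yl]ethylidene}propanedioate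
Conditions: TiCl4, pyridine, THF, 0 → 23 °C
Reagents that add atoms: none
Why: Knoevenagel condensation under TiCl4/pyridine (Lehnert conditions) works for enolisable aliphatic aldehydes, takes the aldehyde in preference to the enone and avoids secondary-amine catalysts that could epimerise the γ-stereocentre through a dienamine.

Step 6
Reactants: 10 1-chloro-3-methylbutan-2-one
Product: 11 3-bromo-1-chloro-3-methylbutan-2-one
Conditions: Br2, AcOH, 0 → 23 °C
Reagents that add atoms: bromine, BrBr
Why: Acid-catalysed α-bromination of a ketone goes through the more substituted enol and away from the carbon that already carries a halogen, so the tertiary isopropyl C–H is replaced.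

Step 7
Reactants: 11 3-bromo-1-chloro-3-methylbutan-2-one
Product: 12 [(1-chloro-3-methylbut-2-en-2-yl)oxy]trimethylsilane
Conditions: Zn dust, Me3SiCl, TMEDA, Et2O, 0 → 23 °C
Reagents that add atoms: chlorotrimethylsilane, C[Si](C)(C)Cl
Why: Reductive silylation of an α-bromo ketone (Reformatsky-type zinc insertion into the weaker tertiary C–Br bond with O-silylation in the flask) gives the tetrasubstituted enol silane regiospecifically, which enolisation of 10 could not do because it would occur on the CH2Cl side.

Step 8
Reactants: 9 dimethyl 2-{2-[(1S)-2-methyl-4-oxocyclohex-2-en-1-yl]ethylidene}propanedioate; 12 [(1-chloro-3-methylbut-2-en-2-yl)oxy]trimethylsilane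
Product: 14 dimethyl (2S)-3,3-dimethyl-2-{[(1S)-2-methyl-4-oxocyclohex-2-en-1-yl]methyl}-4-oxocyclopentane-1,1-dicarboxylate, via open-chain chloroketone malonate 13 (not isolated)
Conditions: [Cu(t-Bu-box)](SbF6)2 (10 mol %, enantiomer matched to the required C11 configuration; t-Bu-box = 2,2′-(propane-2,2-diyl)bis(4-tert-butyl-4,5-dihydro-1,3-oxazole)), (CF3)2CHOH (2 equiv), PhMe/CH2Cl2, −78 → −20 °C; then solvent exchange, Cs2CO3, MeCN, 23 °C
Reagents that add atoms: none
Why: Catalytic enantioselective Mukaiyama–Michael addition to the alkylidene malonate chelated to the copper bis(oxazoline) complex forms the C11–C12 bond with the catalyst, not the remote C7 centre, choosing the face of C11 (set as in the target), and the malonate anion then displaces the primary α-chloride (5-exo-tet, Michael-initiated ring closure) to give the cyclopentanone.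

Step 9
Reactants: 14 dimethyl (2S)-3,3-dimethyl-2-{[(1S)-2-methyl-4-oxocyclohex-2-en-1-yl]methyl}-4-oxocyclopentane-1,1-dicarboxylate
Product: 15 dimethyl (7S)-6,6-dimethyl-7-{[(1S)-2-methyl-4-oxocyclohex-2-en-1-yl]methyl}-1,4-dioxaspiro[4.4]nonane-8,8-dicarboxylate
Conditions: Me3SiOCH2CH2OSiMe3, Me3SiOTf (5 mol %), CH2Cl2, −78 → 0 °C
Reagents that add atoms: 1,2-bis(trimethylsilyloxy)ethane, C[Si](C)(C)OCCO[Si](C)(C)C
Why: Noyori ketalisation converts a saturated ketone into its dioxolane and leaves a conjugated enone alone (the selectivity familiar from the Wieland–Miescher ketone), so C13 is masked while the ring-A enone, which serves here as its own protecting group, stays free.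

Step 10
Reactants: 15 dimethyl (7S)-6,6-dimethyl-7-{[(1S)-2-methyl-4-oxocyclohex-2-en-1-yl]methyl}-1,4-dioxaspiro[4.4]nonane-8,8-dicarboxylate; 16 geranyl bromide
Product: 18 dimethyl (7S)-7-({(1R)-5-[(2E)-3,7-dimethylocta-2,6-dien-1-yl]-2-methyl-4-oxocyclohex-2-en-1-yl}methyl)-6,6-dimethyl-1,4-dioxaspiro[4.4]nonane-8,8-dicarboxylate (both C5 epimers), via lithium dienolate 17 (not isolated)
Conditions: LiN(i-Pr)2, THF, −78 °C; then 16, DMPU, −78 → −20 °C
Reagents that add atoms: none
Why: Kinetic α′-deprotonation of the cyclohexenone at C5 (the only enolisable carbonyl position, since the esters sit on a quaternary carbon and C13 is a ketal) and SN2 alkylation of the cross-conjugated dienolate by the allylic bromide attach the geranyl chain with its E-alkene intact, the new C5 centre being formed as an epimer mixture that is erased in step 13.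

Step 11
Reactants: 18 geranylated enone diester (both C5 epimers)
Product: 19 dimethyl (7S)-7-({(1R)-5-[(2E)-3,7-dimethylocta-2,6-dien-1-yl]-2,2-dimethyl-4-oxocyclohexyl}methyl)-6,6-dimethyl-1,4-dioxaspiro[4.4]nonane-8,8-dicarboxylate (both C5 epimers)
Conditions: Me2CuLi (from MeLi and CuI), Et2O, −40 → 0 °C; aqueous NH4Cl
Reagents that add atoms: lithium dimethylcuprate, [Li+].C[Cu-]C
Why: Conjugate addition of the Gilman cuprate to the β-methyl enone installs the second methyl group of C8, which is not a stereocentre, and spares the methyl esters, the ketal and the isolated trisubstituted alkenes.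

Step 12
Reactants: 19 ring-A ketone diester (both C5 epimers)
Product: 20 (7S)-7-({(1R)-5-[(2E)-3,7-dimethylocta-2,6-dien-1-yl]-2,2-dimethyl-4-oxocyclohexyl}methyl)-6,6-dimethyl-1,4-dioxaspiro[4.4]nonane-8,8-dicarboxylic acid (both C5 epimers)
Conditions: KOH, EtOH/H2O, 80 °C; then 1 M HCl to pH 3, 0 °C
Reagents that add atoms: potassium hydroxide, [K+].[OH-]
Why: Saponification of the geminal diester is done at the ketone stage because ketone, ketal and alkenes tolerate hot alkali whereas the enol silane to come would not, and the 2,2-disubstituted malonic acid does not decarboxylate below about 100 °C.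

Step 13
Reactants: 20 keto diacid (both C5 epimers)
Product: 22 (7S)-7-({(1R)-4-[(tert-butyldimethylsilyl)oxy]-3-[(2E)-3,7-dimethylocta-2,6-dien-1-yl]-6,6-dimethylcyclohex-3-en-1-yl}methyl)-6,6-dimethyl-1,4-dioxaspiro[4.4]nonane-8,8-dicarboxylic acid, via tris(silyl) compound 21 (not isolated)
Conditions: t-BuMe2SiOTf (3.5 equiv), Et3N, CH2Cl2, 0 → 23 °C; then K2CO3 (cat.), MeOH/H2O, 0 °C; pH 4 citrate buffer
Reagents that add atoms: tert-butyldimethylsilyl trifluoromethanesulfonate, CC(C)(C)[Si](C)(C)OS(=O)(=O)C(F)(F)F
Why: Soft enolisation and silylation under equilibrating conditions should give the thermodynamic, tetrasubstituted C5=C9 silyl enol ether (the C1 side is less substituted and neopentyl), which removes the C5 stereocentre, and the two silyl esters formed at the same time are far more labile than the silyl enol ether and are hydrolysed selectively on mild work-up.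

Step 14
Reactants: 22 enol silane diacid
Product: 23 (7S)-7-({(1R)-4-[(tert-butyldimethylsilyl)oxy]-3-[(2E)-3,7-dimethylocta-2,6-dien-1-yl]-6,6-dimethylcyclohex-3-en-1-yl}methyl)-6,6-dimethyl-1,4-dioxaspiro[4.4]nonane-8,8-dicarbonyl dichloride
Conditions: 1-chloro-N,N,2-trimethylprop-1-en-1-amine (2.4 equiv), CH2Cl2, 0 → 23 °C; volatiles removed, used crude
Reagents that add atoms: 1-chloro-N,N,2-trimethylprop-1-en-1-amine, CC(C)=C(Cl)N(C)C
Why: Acid chloride formation with Ghosez's reagent releases an amide instead of HCl, so the acid-labile enol silane and ketal survive, and a malonyl dichloride whose central carbon is quaternary cannot collapse to a ketene.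

Step 15
Reactants: 23 enol silane bis(acyl chloride)
Product: 25 C13-dioxolane of the 1-debenzoyl cage triketone (C3/C5/C7/C11 as in the target; C1–H), via seven-membered diketone acyl chloride 24 (not isolated)
Conditions: 23 in CH2Cl2 added by syringe pump to MgBr2·OEt2 (4 equiv), CH2Cl2 (final 2 mM), 0 → 23 °C; then i-Pr2NEt (4 equiv), 23 °C
Reagents that add atoms: none
Why: Proposed new method: MgBr2 activates one acyl chloride on the quaternary C3, the tetrasubstituted enol silane attacks it through C5 and halide removes the silyl group (C4–C5 bond, intermediate 24), after which i-Pr2NEt enolises the magnesium-chelated C9/C4 diketone toward C1, its only remaining α-position, and that enolate is acylated on carbon by the second acyl chloride (C1–C2 bond). The closest known reactions are the Effenberger annulation of cyclohexanone enol ethers with malonyl dichloride, the Lewis-acid C-acylation of enol silanes by acid chlorides and the MgBr2/amine soft-enolisation acylation of ketones, none of which has been run as a tethered double closure with a dialkylmalonyl dichloride. The first closure makes the seven-membered ring C3–C4–C5–C6–C7–C10–C11 in a 7-(enolexo)-exo-trig mode and the second makes ring B (C1–C2–C3–C4–C5–C9) in a 6-(enolendo)-exo-trig mode, which completes the cage. C5 is set because the C7–C10–C11 tether can deliver the acyl group only to the enol face cis to the C7 arm, C3 is set because with C7 (R) and C11 (S) in place only the acyl chloride cis to C10 on the cyclopentane can reach C5 while the five-membered ring stays outside the cage, and C1 follows because the remaining acyl chloride is then held over the same face of the C1=C9 enol. The step needs carbon rather than oxygen acylation and ring closure rather than chain growth: acylation on the C9 oxygen would demand a nine-membered enol ester in the first closure and a strained bridged enol lactone in the second, C3 has no hydrogen so ketene and pyranone pathways are shut, and high dilution disfavours oligomers.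

Step 16
Reactants: 25 C13-dioxolane of the 1-debenzoyl cage triketone
Product: 27 C13-dioxolane of the target (1-benzoyl cage), via bridgehead lithium enolate 26 (not isolated)
Conditions: lithium 2,2,6,6-tetramethylpiperidide, THF, −78 °C; then PhCOCl, −78 → 0 °C
Reagents that add atoms: benzoyl chloride, O=C(Cl)c1ccccc1
Why: Bridgehead lithiation–acylation of a bicyclo[3.3.1]nonane-2,9-dione removes the only acidic proton (C1–H between the C2 and C9 carbonyls) and the carbanion is benzoylated on carbon, the configuration of the new quaternary C1 being fixed by the cage because the electrophile can only take the exo position the proton left.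

Step 17
Reactants: 27 C13-dioxolane of the target
Product: 28 CNP0110281.1 (target)
Conditions: p-TsOH·H2O (0.2 equiv), THF/H2O (4:1), 45 °C
Reagents that add atoms: water, O
Why: Acid-catalysed hydrolysis of the dioxolane frees the C13 ketone, and the tetraketone, which has no enolisable 1,3-dicarbonyl position, and the trisubstituted alkenes should tolerate the dilute acid.

**Compound list**

1 | 3-ethoxycyclohex-2-en-1-one | CCOC1=CC(=O)CCC1 | starting material
2 | lithium 5-ethoxycyclohexa-1,5-dien-1-olate (dienolate of 1) | CCOC1=CC(O[Li])=CCC1 | intermediate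
3 | allyl 5-ethoxycyclohexa-1,5-dien-1-yl carbonate | CCOC1=CC(OC(=O)OCC=C)=CCC1 | intermediate
4 | (S)-6-allyl-3-ethoxycyclohex-2-en-1-one | CCOC1=CC(=O)[C@@H](CC1)CC=C | intermediate
5 | (6S)-6-allyl-3-ethoxy-1-methylcyclohex-2-en-1-ol (both C1 epimers) | CCOC1=CC(C)(O)[C@@H](CC1)CC=C | intermediate
6 | (S)-4-allyl-3-methylcyclohex-2-en-1-one | O=C1C=C(C)[C@@H](CC1)CC=C | intermediate
7 | 2-[(1S)-2-methyl-4-oxocyclohex-2-en-1-yl]acetaldehyde | O=C1C=C(C)[C@@H](CC1)CC=O | intermediate
8 | dimethyl malonate | COC(=O)CC(=O)OC | starting material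
9 | dimethyl 2-{2-[(1S)-2-methyl-4-oxocyclohex-2-en-1-yl]ethylidene}propanedioate | O=C1C=C(C)[C@@H](CC1)CC=C(C(=O)OC)C(=O)OC | intermediate
10 | 1-chloro-3-methylbutan-2-one | CC(C)C(=O)CCl | starting material
11 | 3-bromo-1-chloro-3-methylbutan-2-one | CC(C)(Br)C(=O)CCl | intermediate
12 | [(1-chloro-3-methylbut-2-en-2-yl)oxy]trimethylsilane | CC(C)=C(CCl)O[Si](C)(C)C | intermediate
13 | dimethyl 2-{(2R)-5-chloro-3,3-dimethyl-1-[(1S)-2-methyl-4-oxocyclohex-2-en-1-yl]-4-oxopentan-2-yl}propanedioate | O=C1C=C(C)[C@@H](CC1)C[C@H](C(C(=O)OC)C(=O)OC)C(C)(C)C(=O)CCl | intermediate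
14 | dimethyl (2S)-3,3-dimethyl-2-{[(1S)-2-methyl-4-oxocyclohex-2-en-1-yl]methyl}-4-oxocyclopentane-1,1-dicarboxylate | O=C1C=C(C)[C@@H](CC1)C[C@H]1C(C)(C)C(=O)CC1(C(=O)OC)C(=O)OC | intermediate
15 | dimethyl (7S)-6,6-dimethyl-7-{[(1S)-2-methyl-4-oxocyclohex-2-en-1-yl]methyl}-1,4-dioxaspiro[4.4]nonane-8,8-dicarboxylate | O=C1C=C(C)[C@@H](CC1)C[C@H]1C(C)(C)C2(OCCO2)CC1(C(=O)OC)C(=O)OC | intermediate
16 | geranyl bromide, (2E)-1-bromo-3,7-dimethylocta-2,6-diene | CC(C)=CCC/C(C)=C/CBr | starting material
17 | lithium dienolate of 15 (C5=C9 enolate, C1=C8 alkene) | [Li]OC1=CC[C@@H](C[C@H]2C(C)(C)C3(OCCO3)CC2(C(=O)OC)C(=O)OC)C(C)=C1 | intermediate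
18 | dimethyl (7S)-7-({(1R)-5-[(2E)-3,7-dimethylocta-2,6-dien-1-yl]-2-methyl-4-oxocyclohex-2-en-1-yl}methyl)-6,6-dimethyl-1,4-dioxaspiro[4.4]nonane-8,8-dicarboxylate (both C5 epimers) | O=C1C=C(C)[C@@H](CC1C/C=C(C)/CCC=C(C)C)C[C@H]1C(C)(C)C2(OCCO2)CC1(C(=O)OC)C(=O)OC | intermediate
19 | dimethyl (7S)-7-({(1R)-5-[(2E)-3,7-dimethylocta-2,6-dien-1-yl]-2,2-dimethyl-4-oxocyclohexyl}methyl)-6,6-dimethyl-1,4-dioxaspiro[4.4]nonane-8,8-dicarboxylate (both C5 epimers) | O=C1CC(C)(C)[C@@H](CC1C/C=C(C)/CCC=C(C)C)C[C@H]1C(C)(C)C2(OCCO2)CC1(C(=O)OC)C(=O)OC | intermediate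
20 | (7S)-7-({(1R)-5-[(2E)-3,7-dimethylocta-2,6-dien-1-yl]-2,2-dimethyl-4-oxocyclohexyl}methyl)-6,6-dimethyl-1,4-dioxaspiro[4.4]nonane-8,8-dicarboxylic acid (both C5 epimers) | O=C1CC(C)(C)[C@@H](CC1C/C=C(C)/CCC=C(C)C)C[C@H]1C(C)(C)C2(OCCO2)CC1(C(=O)O)C(=O)O | intermediate
21 | bis(tert-butyldimethylsilyl) ester of 22 (tris(silyl) compound) | CC(C)=CCC/C(C)=C/CC1=C(O[Si](C)(C)C(C)(C)C)CC(C)(C)[C@@H](C1)C[C@H]1C(C)(C)C2(OCCO2)CC1(C(=O)O[Si](C)(C)C(C)(C)C)C(=O)O[Si](C)(C)C(C)(C)C | intermediate
22 | (7S)-7-({(1R)-4-[(tert-butyldimethylsilyl)oxy]-3-[(2E)-3,7-dimethylocta-2,6-dien-1-yl]-6,6-dimethylcyclohex-3-en-1-yl}methyl)-6,6-dimethyl-1,4-dioxaspiro[4.4]nonane-8,8-dicarboxylic acid | CC(C)=CCC/C(C)=C/CC1=C(O[Si](C)(C)C(C)(C)C)CC(C)(C)[C@@H](C1)C[C@H]1C(C)(C)C2(OCCO2)CC1(C(=O)O)C(=O)O | intermediate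
23 | (7S)-7-({(1R)-4-[(tert-butyldimethylsilyl)oxy]-3-[(2E)-3,7-dimethylocta-2,6-dien-1-yl]-6,6-dimethylcyclohex-3-en-1-yl}methyl)-6,6-dimethyl-1,4-dioxaspiro[4.4]nonane-8,8-dicarbonyl dichloride | CC(C)=CCC/C(C)=C/CC1=C(O[Si](C)(C)C(C)(C)C)CC(C)(C)[C@@H](C1)C[C@H]1C(C)(C)C2(OCCO2)CC1(C(=O)Cl)C(=O)Cl | intermediate
24 | seven-membered diketone acyl chloride (C4–C5 bond formed, C2 still COCl; C3/C5/C7/C11 as in the target) | CC(C)=CCC/C(C)=C/C[C@@]12C[C@@H](C[C@H]3C(C)(C)C4(OCCO4)C[C@]3(C1=O)C(=O)Cl)C(C)(C)CC2=O | intermediate
25 | C13-dioxolane of the 1-debenzoyl cage triketone (C3/C5/C7/C11 as in the target; C1–H) | CC(C)=CCC/C(C)=C/C[C@@]12C[C@H]3C[C@H]4C(C)(C)C5(OCCO5)C[C@]4(C1=O)C(=O)[C@@H](C2=O)C3(C)C | intermediate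
26 | bridgehead (C1) lithium enolate of 25 | CC(C)=CCC/C(C)=C/C[C@@]12C[C@H]3C[C@H]4C(C)(C)C5(OCCO5)C[C@]4(C1=O)C(=O)[C@@]([Li])(C2=O)C3(C)C | intermediate
27 | C13-dioxolane of the target (1-benzoyl cage; all centres as in the target) | CC(C)=CCC/C(C)=C/C[C@@]12C[C@H]3C[C@H]4C(C)(C)C5(OCCO5)C[C@]4(C1=O)C(=O)[C@@](C(=O)c1ccccc1)(C2=O)C3(C)C | intermediate
28 | CNP0110281.1, (1S,3S,5R,7R,11S)-1-benzoyl-5-geranyl cage tetraketone (numbering of the plan) | CC(C)=CCC/C(C)=C/C[C@@]12C[C@H]3C[C@H]4C(C)(C)C(=O)C[C@]4(C1=O)C(=O)[C@@](C(=O)c1ccccc1)(C2=O)C3(C)C | target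

**Step count and risks**

Total step count: 17. Longest linear sequence: 15 (steps 1–5 and 8–17; steps 6–7 make the side reagent 12).

Steps most likely to fail:

1. Step 15 (proposed new method). Chain growth may outrun ring closure, the first acylation may engage the acyl chloride trans to C10 (a dead end), or the second acylation may stall or go to oxygen once the seven-membered ring exists. The fallback separates the two acylations into known reactions and sets out from 23. 23 is added slowly to ZnCl2 in CH2Cl2/Et2O (Lewis-acid C-acylation of an enol silane by an acid chloride) so that only the seven-membered ring closes. The surviving acyl chloride of 24 is trapped in the flask with pentafluorophenol and Et3N as the isolable pentafluorophenyl ester of the seven-membered diketone F1. After purification, F1 is treated with KN(SiMe3)2 in THF (−78 → 0 °C): the C9 ketone can enolise only toward C1, and a Claisen-type intramolecular C-acylation by the active ester closes ring B, returning to the route at 25.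

2. Step 8. The Lewis-acidic copper catalyst may ionise the allylic chloride of 12 to an oxyallyl cation instead of promoting conjugate addition, and facial control at C11 may erode with this hindered, weakly nucleophilic enol silane. The fallback sets out from 9 and 11. Activated zinc dust in THF at 0 °C converts 11 into its bromozinc enolate F2 (a Reformatsky reagent) in the presence of 9. Conjugate addition without any halophilic Lewis acid gives the zinc malonate of 13, which closes to the cyclopentanone on warming with NaI and DMPU. C11 is then formed without control, and 14 is separated by chromatography from its C11 epimer, dimethyl (2R)-3,3-dimethyl-2-{[(1S)-2-methyl-4-oxocyclohex-2-en-1-yl]methyl}-4-oxocyclopentane-1,1-dicarboxylate F3; the route is rejoined at 14.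

3. Step 13. The liberated malonic acid may protodesilylate the enol silane during the selective hydrolysis of the silyl esters, the work-up or the chlorination of step 14. The fallback sets out from 20. 20 is persilylated as in step 13, but the tris(silyl) compound 21 is isolated by a non-aqueous work-up (pentane, filtration of the ammonium triflate). Its two silyl esters are then converted directly into acyl chlorides with oxalyl chloride and catalytic DMF in CH2Cl2 at 0 °C (neutral conditions, silyl chloride as by-product), so that no free carboxylic acid is ever present beside the enol silane. The route is rejoined at 23.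

Further compounds
F1 | step 15 | pentafluorophenyl ester of the seven-membered diketone (aryl ester in place of the acyl chloride of 24) | CC(C)=CCC/C(C)=C/C[C@@]12C[C@@H](C[C@H]3C(C)(C)C4(OCCO4)C[C@]3(C1=O)C(=O)Oc1c(F)c(F)c(F)c(F)c1F)C(C)(C)CC2=O
F2 | step 8 | bromozinc enolate of 11 | CC(C)=C(CCl)O[Zn]Br
F3 | step 8 | dimethyl (2R)-3,3-dimethyl-2-{[(1S)-2-methyl-4-oxocyclohex-2-en-1-yl]methyl}-4-oxocyclopentane-1,1-dicarboxylate (C11 epimer of 14) | O=C1C=C(C)[C@@H](CC1)C[C@@H]1C(C)(C)C(=O)CC1(C(=O)OC)C(=O)OC
F0 | step 13 | none | none
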